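**Retrosynthetic overview**

- The strategy rests on C4 of ring A: a tertiary carbinol carbon bonded to C3, C5 and the C15 methyl, with its hydroxyl axial on the β face of the trans-decalin, 1,3-syn to the C6 oxygen and the C14 methyl. Cutting C3–C4 gives an acetyl group on C5 of ring B and a C3 carbanion, made from a primary iodide with SmI2 (Barbier closure of ring A).
- The C6–O acyl bond is cut first in the retrosynthetic sense: phenol-silylated isoferuloyl chloride is put on the only secondary hydroxyl of the 4β,6β-diol.
- The ring B iodo ketone is traced to (S)-piperitone, which supplies ring B, C7 and the C14 methyl. C1 to C3 come from a Hosomi–Sakurai allylation at C10 anti to the C6 silyloxy group, C4 and C15 from a C5 vinyllithium and an acetyl donor, and the C6 carbinol from a cis-selective hydride reduction.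
- Ring order: ring B is purchased and ring A is closed in step 8. The C6 oxygen stays silylated through the closure, because a free hydroxyl would protonate the alkylsamarium.

Key step: step 8

Assumption: (S)-(+)-piperitone is taken as commercially available in high enantiomeric purity; eudesmane numbering (C1 to C15) is used for all ring B intermediates.

**Route**

Step 1
Reactants: 1 (S)-piperitone
Product: 3 (6S)-2-bromo-3-methyl-6-(propan-2-yl)cyclohex-2-en-1-one, via dibromo ketone 2 (not isolated)
Conditions: Br2, CH2Cl2, 0 °C; then Et3N, 0 °C to rt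
Reagents that add atoms: bromine, BrBr
Why: Bromination–dehydrobromination of an enone: anti addition of Br2 to the C5=C10 double bond gives 2, from which Et3N removes the acidic C5 proton and expels the tertiary C10 bromide (E1cB) to restore conjugation; no stereocentre is formed, and the C7 centre, α' to the ketone, should survive brief contact with the weak amine base at 0 °C.

Step 2
Reactants: 3 (6S)-2-bromo-3-methyl-6-(propan-2-yl)cyclohex-2-en-1-one
Product: 4 (1R,6S)-2-bromo-3-methyl-6-(propan-2-yl)cyclohex-2-en-1-ol (hydroxyl cis to isopropyl)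
Conditions: LiBH(s-Bu)3 (L-Selectride), THF, −78 °C; then H2O
Reagents that add atoms: none
Why: 1,2-Reduction of an enone by a bulky trialkylborohydride (the β,β-disubstituted, α-brominated double bond resists conjugate hydride addition): as in the reduction of menthone to neomenthol, the hindered hydride should avoid the axial trajectory, which runs gauche to the C7 isopropyl group and past the axial C8 hydrogen, and attack C6 equatorially, so that the new C6 centre (R) carries a pseudoaxial hydroxyl cis to the isopropyl group.

Step 3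
Reactants: 4 (1R,6S)-2-bromo-3-methyl-6-(propan-2-yl)cyclohex-2-en-1-ol
Product: 5 tert-butyl{[(1R,6S)-2-bromo-3-methyl-6-(propan-2-yl)cyclohex-2-en-1-yl]oxy}dimethylsilane
Conditions: TBSOTf, 2,6-lutidine, CH2Cl2, 0 °C
Reagents that add atoms: tert-butyldimethylsilyl trifluoromethanesulfonate, CC(C)(C)[Si](C)(C)OS(=O)(=O)C(F)(F)F
Why: Silylation of a hindered secondary allylic alcohol with a silyl triflate and a non-nucleophilic base; no stereocentre is affected, and the bulky silyl ether later shields the β face of ring B.

Step 4
Reactants: 5 tert-butyl{[(1R,6S)-2-bromo-3-methyl-6-(propan-2-yl)cyclohex-2-en-1-yl]oxy}dimethylsilane; 6 N-methoxy-N-methylacetamide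
Product: 8 1-[(5S,6R)-6-(tert-butyldimethylsilyloxy)-2-methyl-5-(propan-2-yl)cyclohex-1-en-1-yl]ethan-1-one, via vinyllithium 7 (not isolated)
Conditions: t-BuLi (2 equiv), Et2O, −78 °C; then 6, −78 to 0 °C; then H2O
Reagents that add atoms: none
Why: Bromine–lithium exchange gives vinyllithium 7 (the ring forbids β-elimination of silanolate to an allene, and a 1,3 oxygen-to-carbon silyl shift is slow at −78 °C), which is acylated by 6 through a stable chelated tetrahedral adduct that cannot over-add (Weinreb ketone synthesis); no stereocentre is formed.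

Step 5
Reactants: 8 1-[(5S,6R)-6-(tert-butyldimethylsilyloxy)-2-methyl-5-(propan-2-yl)cyclohex-1-en-1-yl]ethan-1-one; 9 allyltrimethylsilane
Product: 11 1-[(1S,2R,3S,6S)-2-(tert-butyldimethylsilyloxy)-6-methyl-3-(propan-2-yl)-6-(prop-2-en-1-yl)cyclohexyl]ethan-1-one, via titanium enolate 10 (not isolated)
Conditions: TiCl4, CH2Cl2, −78 °C; then H2O, −78 °C to rt
Reagents that add atoms: none
Why: Hosomi–Sakurai conjugate allylation: TiCl4 activates the acetyl group and the allylsilane should attack the β carbon C10 from the α face, anti to the C6 silyloxy group that A(1,2) strain with the acetyl group and the cis isopropyl group hold pseudoaxial on the β face, which sets the quaternary centre C10 (C14 methyl β, allyl α); titanium enolate 10 is then protonated at C5 from the α face, away from the axial C14 methyl and C6 silyloxy groups, which places the acetyl group equatorial (C5, S).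

Step 6
Reactants: 11 1-[(1S,2R,3S,6S)-2-(tert-butyldimethylsilyloxy)-6-methyl-3-(propan-2-yl)-6-(prop-2-en-1-yl)cyclohexyl]ethan-1-one
Product: 13 1-[(1S,2R,3S,6S)-2-(tert-butyldimethylsilyloxy)-6-(3-hydroxypropyl)-6-methyl-3-(propan-2-yl)cyclohexyl]ethan-1-one, via alkylborane 12 (not isolated)
Conditions: 9-BBN, THF, 0 °C to rt; then NaBO3·4H2O, H2O, rt
Reagents that add atoms: sodium perborate, [Na+].[Na+].O[B-]1(O)OO[B-](O)(O)OO1
Why: Anti-Markovnikov hydroboration–oxidation: 9-BBN should react with the terminal alkene much faster than with the methyl ketone flanked by the quaternary C10 and the C6 silyloxy carbon, and the C–B bond is oxidised by mild perborate without strong base, so neither β-elimination of silanol nor epimerisation at C5 is expected; no stereocentre is formed.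

Step 7
Reactants: 13 1-[(1S,2R,3S,6S)-2-(tert-butyldimethylsilyloxy)-6-(3-hydroxypropyl)-6-methyl-3-(propan-2-yl)cyclohexyl]ethan-1-one
Product: 14 1-[(1S,2R,3S,6S)-2-(tert-butyldimethylsilyloxy)-6-(3-iodopropyl)-6-methyl-3-(propan-2-yl)cyclohexyl]ethan-1-one
Conditions: I2, PPh3, imidazole, CH2Cl2, 0 °C to rt
Reagents that add atoms: iodine, II
Why: Appel-type iodination: the primary alcohol is activated as an alkoxyphosphonium ion and displaced by iodide (SN2) under buffered conditions that leave the ketone, its α centre and the silyl ether untouched.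

Step 8
Reactants: 14 1-[(1S,2R,3S,6S)-2-(tert-butyldimethylsilyloxy)-6-(3-iodopropyl)-6-methyl-3-(propan-2-yl)cyclohexyl]ethan-1-one
Product: 16 6β-(tert-butyldimethylsilyloxy)-5α,7αH-eudesman-4β-ol, via alkylsamarium 15 (not isolated)
Conditions: SmI2 (2.5 equiv), HMPA, THF, −78 to 0 °C; then H2O
Reagents that add atoms: none
Why: SmI2 activated by HMPA transfers one electron to the C3–I bond, the primary radical is reduced again to alkylsamarium 15 (divalent samarium becoming trivalent), and this adds to the C4 carbonyl; the closest known reaction type is the SmI2-mediated intramolecular Barbier cyclisation of ω-iodoalkyl ketones. Ring A closes by 6-exo-trig attack of C3 on the acetyl carbon and is trans-fused, because C1 and the acetyl group are both equatorial on the ring B chair (C14 methyl and C6 silyloxy axial, isopropyl equatorial). The new stereocentre C4 is set by the chair transition state: the acetyl methyl C15 takes the equatorial α position, since the alternative would place it 1,3-diaxial to both the C14 methyl and the 6β oxygen, so the carbonyl oxygen bound to trivalent samarium sits axial on the β face beside the 6β oxygen and C3 bonds from the α side, giving 4β-OH and 4α-CH3; any coordination of samarium to the 6β ether oxygen works in the same direction. The step needs carbonyl addition to win over protonation or enolisation, which the silyl ether at C6 (no hydroxyl proton near the carbanion) and the low basicity of alkylsamariums should secure, and it needs diastereoselectivity at C4, which the two axial β substituents on C10 and C6 secure. The medium is neither acidic nor basic, so the β-silyloxy ketone should neither eliminate nor epimerise at C5 before it cyclises.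

Step 9
Reactants: 16 6β-(tert-butyldimethylsilyloxy)-5α,7αH-eudesman-4β-ol
Product: 17 5α,7αH-eudesmane-4β,6β-diol, (4S,5S,6R,7S,10R)
Conditions: 48% aq. HF, MeCN, rt
Reagents that add atoms: none
Why: Fluoride-driven desilylation: HF is small enough to reach the axial, flanked C6 silyl ether, while the tertiary C4 alcohol should not ionise in aqueous acetonitrile; no stereocentre is touched.

Step 10
Reactants: 18 isoferulic acid
Product: 20 (E)-3-[3-(tert-butyldimethylsilyloxy)-4-methoxyphenyl]prop-2-enoic acid, via bis-silyl compound 19 (not isolated)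
Conditions: TBSCl, imidazole, DMF, rt; then AcOH, THF, H2O, rt
Reagents that add atoms: tert-butyldimethylsilyl chloride, CC(C)(C)[Si](C)(C)Cl
Why: Imidazole-promoted silylation of both phenol and acid gives 19, whose silyl ester is far more labile than the aryl silyl ether and is hydrolysed selectively by aqueous acetic acid.

Step 11
Reactants: 20 (E)-3-[3-(tert-butyldimethylsilyloxy)-4-methoxyphenyl]prop-2-enoic acid
Product: 21 (E)-3-[3-(tert-butyldimethylsilyloxy)-4-methoxyphenyl]prop-2-enoyl chloride
Conditions: (COCl)2, DMF (cat.), CH2Cl2, 0 °C to rt; used crude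
Reagents that add atoms: oxalyl chloride, O=C(Cl)C(=O)Cl
Why: Acid chloride formation through the DMF-derived chloroiminium ion (Vilsmeier-type activation) at low temperature should preserve the E double bond and the aryl silyl ether.

Step 12
Reactants: 17 5α,7αH-eudesmane-4β,6β-diol; 21 (E)-3-[3-(tert-butyldimethylsilyloxy)-4-methoxyphenyl]prop-2-enoyl chloride
Product: 22 4β-hydroxy-5α,7αH-eudesman-6β-yl (E)-3-[3-(tert-butyldimethylsilyloxy)-4-methoxyphenyl]prop-2-enoate
Conditions: DMAP, Et3N, CH2Cl2, rt to 40 °C
Reagents that add atoms: none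
Why: DMAP-catalysed acylation through the N-acylpyridinium ion: the axial secondary C6 hydroxyl, though hindered, is the only hydroxyl acylated at a useful rate because the tertiary C4 hydroxyl is inert under these conditions, and C6 keeps its configuration since its C–O bond is not broken.

Step 13
Reactants: 22 4β-hydroxy-5α,7αH-eudesman-6β-yl (E)-3-[3-(tert-butyldimethylsilyloxy)-4-methoxyphenyl]prop-2-enoate
Product: 23 4β-hydroxy-5α,7αH-eudesman-6β-yl (E)-isoferulate, (1R,2S,4aR,8S,8aS)-8-hydroxy-4a,8-dimethyl-2-(propan-2-yl)decahydronaphthalen-1-yl (2E)-3-(3-hydroxy-4-methoxyphenyl)prop-2-enoate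
Conditions: Bu4NF, AcOH, THF, 0 °C
Reagents that add atoms: none
Why: Fluoride cleavage of the aryl silyl ether, buffered with acetic acid so that neither phenoxide nor fluoride attacks the hindered cinnamate ester or isomerises its E double bond, releases the phenol of the target.

**Compound list**

1 | (S)-piperitone, (6S)-3-methyl-6-(propan-2-yl)cyclohex-2-en-1-one | CC1=CC(=O)[C@H](C(C)C)CC1 | starting material
2 | (6S)-2,3-dibromo-3-methyl-6-(propan-2-yl)cyclohexan-1-one (trans dibromide, configuration at the two C–Br carbons not defined) | CC1(Br)C(Br)C(=O)[C@H](C(C)C)CC1 | intermediate (not isolated)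
3 | (6S)-2-bromo-3-methyl-6-(propan-2-yl)cyclohex-2-en-1-one | CC1=C(Br)C(=O)[C@H](C(C)C)CC1 | intermediate
4 | (1R,6S)-2-bromo-3-methyl-6-(propan-2-yl)cyclohex-2-en-1-ol (OH cis to isopropyl) | O[C@H]1C(Br)=C(C)CC[C@H]1C(C)C | intermediate
5 | tert-butyl{[(1R,6S)-2-bromo-3-methyl-6-(propan-2-yl)cyclohex-2-en-1-yl]oxy}dimethylsilane | CC(C)(C)[Si](C)(C)O[C@H]1C(Br)=C(C)CC[C@H]1C(C)C | intermediate
6 | N-methoxy-N-methylacetamide | CON(C)C(C)=O | starting material
7 | [(5S,6R)-6-(tert-butyldimethylsilyloxy)-2-methyl-5-(propan-2-yl)cyclohex-1-en-1-yl]lithium | CC(C)(C)[Si](C)(C)O[C@H]1C([Li])=C(C)CC[C@H]1C(C)C | intermediate (not isolated)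
8 | 1-[(5S,6R)-6-(tert-butyldimethylsilyloxy)-2-methyl-5-(propan-2-yl)cyclohex-1-en-1-yl]ethan-1-one | CC(C)(C)[Si](C)(C)O[C@H]1C(C(C)=O)=C(C)CC[C@H]1C(C)C | intermediate
9 | allyltrimethylsilane | C=CC[Si](C)(C)C | starting material
10 | trichlorotitanium enolate of 11 (C5=C4 enolate, geometry not defined; C6 R, C7 S, C10 S) | CC(C)(C)[Si](C)(C)O[C@H]1C(=C(C)O[Ti](Cl)(Cl)Cl)[C@](C)(CC=C)CC[C@H]1C(C)C | intermediate (not isolated)
11 | 1-[(1S,2R,3S,6S)-2-(tert-butyldimethylsilyloxy)-6-methyl-3-(propan-2-yl)-6-(prop-2-en-1-yl)cyclohexyl]ethan-1-one (acetyl, silyloxy, isopropyl and methyl on the β face, allyl on the α face) | CC(C)(C)[Si](C)(C)O[C@H]1[C@@H](C(C)=O)[C@](C)(CC=C)CC[C@H]1C(C)C | intermediate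
12 | B-alkyl-9-borabicyclo[3.3.1]nonane from 11 (boron on C3) | CC(C)(C)[Si](C)(C)O[C@H]1[C@@H](C(C)=O)[C@](C)(CCCB2C3CCCC2CCC3)CC[C@H]1C(C)C | intermediate (not isolated)
13 | 1-[(1S,2R,3S,6S)-2-(tert-butyldimethylsilyloxy)-6-(3-hydroxypropyl)-6-methyl-3-(propan-2-yl)cyclohexyl]ethan-1-one | CC(C)(C)[Si](C)(C)O[C@H]1[C@@H](C(C)=O)[C@](C)(CCCO)CC[C@H]1C(C)C | intermediate
14 | 1-[(1S,2R,3S,6S)-2-(tert-butyldimethylsilyloxy)-6-(3-iodopropyl)-6-methyl-3-(propan-2-yl)cyclohexyl]ethan-1-one | CC(C)(C)[Si](C)(C)O[C@H]1[C@@H](C(C)=O)[C@](C)(CCCI)CC[C@H]1C(C)C | intermediate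
15 | C3 diiodosamarium alkyl from 14 (trivalent samarium) | CC(C)(C)[Si](C)(C)O[C@H]1[C@@H](C(C)=O)[C@](C)(CCC[Sm](I)I)CC[C@H]1C(C)C | intermediate (not isolated)
16 | 6β-(tert-butyldimethylsilyloxy)-5α,7αH-eudesman-4β-ol, (4S,5S,6R,7S,10R) | CC(C)(C)[Si](C)(C)O[C@H]1[C@@H]2[C@](C)(CCC[C@]2(C)O)CC[C@H]1C(C)C | intermediate
17 | 5α,7αH-eudesmane-4β,6β-diol, (4S,5S,6R,7S,10R) | O[C@H]1[C@@H]2[C@](C)(CCC[C@]2(C)O)CC[C@H]1C(C)C | intermediate
18 | isoferulic acid | COc1ccc(/C=C/C(=O)O)cc1O | starting material
19 | tert-butyldimethylsilyl (E)-3-[3-(tert-butyldimethylsilyloxy)-4-methoxyphenyl]prop-2-enoate | COc1ccc(/C=C/C(=O)O[Si](C)(C)C(C)(C)C)cc1O[Si](C)(C)C(C)(C)C | intermediate (not isolated)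
20 | (E)-3-[3-(tert-butyldimethylsilyloxy)-4-methoxyphenyl]prop-2-enoic acid | COc1ccc(/C=C/C(=O)O)cc1O[Si](C)(C)C(C)(C)C | intermediate
21 | (E)-3-[3-(tert-butyldimethylsilyloxy)-4-methoxyphenyl]prop-2-enoyl chloride | COc1ccc(/C=C/C(Cl)=O)cc1O[Si](C)(C)C(C)(C)C | intermediate
22 | 4β-hydroxy-5α,7αH-eudesman-6β-yl (E)-3-[3-(tert-butyldimethylsilyloxy)-4-methoxyphenyl]prop-2-enoate | COc1ccc(/C=C/C(=O)O[C@H]2[C@@H]3[C@](C)(CCC[C@]3(C)O)CC[C@H]2C(C)C)cc1O[Si](C)(C)C(C)(C)C | intermediate
23 | 4β-hydroxy-5α,7αH-eudesman-6β-yl (E)-isoferulate, (4S,5S,6R,7S,10R) | COc1ccc(/C=C/C(=O)O[C@H]2[C@@H]3[C@](C)(CCC[C@]3(C)O)CC[C@H]2C(C)C)cc1O | target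

**Step count and risks**

Total step count: 13. Longest linear sequence: 11 steps (steps 1 to 9, 12 and 13, from 1); steps 10 and 11 form the side branch.

Steps most likely to fail:

1. Step 5. In titanium enolate 10 the C6–O bond lies parallel to the enolate π system, so loss of silanolate (addition–elimination) may compete with protonation; allyl transfer to the hindered tetrasubstituted double bond may also be slow or go partly to the β face. Fallback: starting from 8, the allyl group would be transferred as allylcopper (allylmagnesium bromide, CuBr·SMe2, Me3SiCl, THF, −78 °C). This adds in conjugate fashion without a strong Lewis acid, and the enolate is trapped at once as the neutral trimethylsilyl enol ether F1, which cannot expel silanolate. Mild hydrolysis (AcOH, THF, H2O, 0 °C), with protonation from the α face, comes back to the route at 11.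

2. Step 8. The alkylsamarium may be protonated or abstract hydrogen before it reaches the hindered carbonyl, so that reductive loss of iodine competes with ring closure. Fallback: starting from 14, the carbanion would be made by a two-electron route. Iodine–lithium exchange with t-BuLi (2 equiv, pentane–Et2O, −100 to −78 °C), which on a primary iodide should outrun addition of the reagent to the hindered ketone, gives the alkyllithium F2. This closes ring A through the same chair transition state, and aqueous quench comes back to the route at 16.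

3. Step 2. Hydride may be delivered along the axial trajectory to a larger extent than expected, which would give the C6 epimer. Fallback: starting from 3, the opposite preference of a small hydride would be used on purpose. Luche reduction (NaBH4, CeCl3·7H2O, MeOH, −40 °C) should deliver hydride axially to give the trans alcohol (1S,6S)-2-bromo-3-methyl-6-(propan-2-yl)cyclohex-2-en-1-ol F3. Mitsunobu inversion with 4-nitrobenzoic acid (PPh3, diisopropyl azodicarboxylate, THF), the same operation that converts menthol into a neomenthyl ester, would give the cis 4-nitrobenzoate F4. Methanolysis (K2CO3, MeOH) comes back to the route at 4.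

Further compounds
F1 | step 5 | trimethylsilyl enol ether of 11 (C5=C4, geometry not defined) | CC(C)(C)[Si](C)(C)O[C@H]1C(=C(C)O[Si](C)(C)C)[C@](C)(CC=C)CC[C@H]1C(C)C
F2 | step 8 | C3 alkyllithium from 14 | CC(C)(C)[Si](C)(C)O[C@H]1[C@@H](C(C)=O)[C@](C)(CCC[Li])CC[C@H]1C(C)C
F3 | step 2 | (1S,6S)-2-bromo-3-methyl-6-(propan-2-yl)cyclohex-2-en-1-ol | O[C@@H]1C(Br)=C(C)CC[C@H]1C(C)C
F4 | step 2 | (1R,6S)-2-bromo-3-methyl-6-(propan-2-yl)cyclohex-2-en-1-yl 4-nitrobenzoate | O=C(O[C@H]1C(Br)=C(C)CC[C@H]1C(C)C)c1ccc(cc1)[N+](=O)[O-]
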